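**Plan**

- Retrosynthesis cuts, in order: the ester C–O bond (acid 17 + epoxy ketol 12), the two C–O bonds of the oxirane (enone 11), then the ring C–C bond between the carbinol carbon C-6 and the isopropenyl-bearing carbon C-5 (carvone numbering: C-1 ketone, C-2 methyl-bearing), which opens the carbocycle to the acyclic (Z)-2-oxo-dienal 10.
- Enabling feature: ring carbon C-6 carries oxygen and sits between the ring ketone C-1 and C-5, whose substituent is CH2=C(CH3)–. This O–C6–C5–C(CH3)=CH2 homoallylic alcohol array next to a ketone is the retron of a carbonyl-ene reaction between the aldehyde of a 1,2-dicarbonyl (a two-point binder for a chiral Lewis acid) and a 2-methylprop-1-enyl alkene.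
- Forward: a Z-selective Wittig reaction joins a C4 ketone to a C6 ylide; diol release and double oxidation give 10; the enantioselective ene reaction closes the six-membered ring (step 6); the oxirane ring follows (step 7); the side-chain acid (three steps from prenol and tigloyl chloride) is attached last.
- Stereochemistry: C-5 and C-6 from the chiral bis(oxazoline) complex of divalent copper (absolute) and the half-chair ene transition state (trans); the oxirane carbons by substrate control, anti to isopropenyl; the (Z)-alkene from the α-alkoxy-ketone Wittig reaction; both (E)-enoates from tiglic acid geometry and E-selective SeO2 oxidation.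

Key step: step 6

Assumption: the dioxolane CH carbon of 4 becomes the ketone carbon of 10, so 4 is used as the racemate (either enantiomer serves equally) and this centre is written without configuration in 4, 5, 6, 8 and 9.

**Step 1**
Reactants: 1 5-bromo-2-methylpent-2-ene; 2 triphenylphosphine
Product: 3 (4-methylpent-3-en-1-yl)triphenylphosphonium bromide
Conditions: MeCN, reflux
Reagents that add atoms: none
Why: SN2 quaternisation of a primary alkyl bromide by triphenylphosphine (phosphonium salt formation), which should go cleanly because the bromide is unhindered and the trisubstituted alkene is inert.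

**Step 2**
Reactants: 4 methyl 2,2-dimethyl-1,3-dioxolane-4-carboxylate
Product: 6 1-(2,2-dimethyl-1,3-dioxolan-4-yl)ethan-1-one, via N-methoxy-N-methylamide 5 (not isolated)
Conditions: MeNH(OMe)·HCl, i-PrMgCl, THF, −20 °C; then MeMgBr, −20 → 0 °C; aq NH4Cl
Reagents that add atoms: methylmagnesium bromide, C[Mg]Br; N,O-dimethylhydroxylamine hydrochloride, CNOC.Cl (its atoms remain only in 5)
Why: one-pot ester aminolysis by the magnesium amide followed by ketone synthesis from the N-methoxy-N-methylamide, where the chelated tetrahedral adduct should prevent a second addition of MeMgBr.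

**Step 3**
Reactants: 3 (4-methylpent-3-en-1-yl)triphenylphosphonium bromide; 6 1-(2,2-dimethyl-1,3-dioxolan-4-yl)ethan-1-one
Product: 8 2,2-dimethyl-4-[(2Z)-6-methylhepta-2,5-dien-2-yl]-1,3-dioxolane, via phosphonium ylide 7 (not isolated)
Conditions: KN(SiMe3)2, THF, −78 → 0 °C; then 6, −78 °C → rt
Reagents that add atoms: none
Why: Wittig olefination of an α-alkoxy ketone with a non-stabilised ylide under salt-free conditions, a combination known to place the oxygen-bearing carbon cis to the incoming chain, so the (Z)-trisubstituted alkene needed for the later ring closure is expected as the main isomer.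

**Step 4**
Reactants: 8 2,2-dimethyl-4-[(2Z)-6-methylhepta-2,5-dien-2-yl]-1,3-dioxolane
Product: 9 (3Z)-3,7-dimethylocta-3,6-diene-1,2-diol
Conditions: AcOH/H2O/THF (3:1:1), 40 °C
Reagents that add atoms: none
Why: mild acid-catalysed acetal hydrolysis, which should free the diol without hydrating or isomerising the two trisubstituted alkenes.

**Step 5**
Reactants: 9 (3Z)-3,7-dimethylocta-3,6-diene-1,2-diol
Product: 10 (3Z)-3,7-dimethyl-2-oxoocta-3,6-dienal
Conditions: (COCl)2, DMSO, CH2Cl2, −78 °C; i-Pr2NEt, −78 → −20 °C; cold non-aqueous work-up, used crude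
Reagents that add atoms: none
Why: double Swern oxidation of a vicinal diol, which gives the 1,2-dicarbonyl without C–C cleavage, with a hindered amine and low temperature chosen to avoid deprotonation at the doubly allylic CH2 and loss of the (Z)-geometry.

**Step 6**
Reactants: 10 (3Z)-3,7-dimethyl-2-oxoocta-3,6-dienal
Product: 11 (5R,6R)-6-hydroxy-2-methyl-5-(prop-1-en-2-yl)cyclohex-2-en-1-one
Conditions: [Cu(L)(H2O)2](SbF6)2 (10 mol %; L = 2,2'-(propane-2,2-diyl)bis[(4R)-4-tert-butyl-4,5-dihydro-1,3-oxazole]), 4 Å molecular sieves, CH2Cl2, −40 → 0 °C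
Reagents that add atoms: none
Why: Proposed new method: the closest known reaction types are the enantioselective intermolecular carbonyl-ene reaction of glyoxylate esters catalysed by bis(oxazoline) complexes of divalent copper and the Lewis-acid intramolecular carbonyl-ene closure of citronellal-type aldehydes, merged here on a tethered 2-oxo-aldehyde that binds the square-planar copper centre through both carbonyl oxygens (five-membered chelate, s-cis), so that the aldehyde carbon is strongly activated while the conjugated, fully substituted ketone carbon is not attacked. The trisubstituted alkene adds through its proximal carbon (C-6 of 10, which becomes C-5 of 11) to the aldehyde carbon (C-1 of 10, which becomes C-6 of 11) with concerted transfer of an allylic hydrogen from a terminal methyl group to the aldehyde oxygen, which forms the ring bond and releases the isopropenyl group and the free hydroxyl in one event without a by-product. The carbocycle closes in the 6-exo mode with respect to both π bonds (the aldehyde oxygen and the distal alkene carbon stay outside the ring), and the (Z)-enone holds the two reacting ends on the same side. The trans relation of hydroxyl and isopropenyl should follow from a half-chair transition state in which the chelated C–O bond lies in the ketone plane (pseudo-equatorial) and the 2-methylpropenyl unit is also pseudo-equatorial, as in isopulegol formation. The absolute configuration is set by the ligand, whose tert-butyl group beside the bound aldehyde blocks one face; by analogy with the glyoxylate reaction, where the (S,S)-ligand leads to Si-face attack, the (R,R)-ligand should direct the alkene to the Re face and give (5R,6R)-11, and the mirror-image ligand is available should the tether invert this sense. The step needs face selectivity at the aldehyde, aldehyde-over-ketone chemoselectivity and suppression of the uncatalysed racemic background, which are secured respectively by the C2-symmetric ligand, by chelation together with conjugation of the ketone, and by low temperature with exclusion of water.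

**Step 7**
Reactants: 11 (5R,6R)-6-hydroxy-2-methyl-5-(prop-1-en-2-yl)cyclohex-2-en-1-one
Product: 12 (1S,3R,4R,6S)-3-hydroxy-1-methyl-4-(prop-1-en-2-yl)-7-oxabicyclo[4.1.0]heptan-2-one
Conditions: 30% aq H2O2, NaOH (0.2 equiv), MeOH, −10 → 0 °C
Reagents that add atoms: hydrogen peroxide, OO
Why: Weitz–Scheffer nucleophilic epoxidation, in which, as with carvone itself, hydroperoxide anion should add axially to the β-carbon of the half-chair that keeps isopropenyl and hydroxyl equatorial and the enolate then closes on the O–O bond, so the oxirane forms anti to isopropenyl (1S,6S) while the electron-rich isopropenyl alkene is left alone.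

**Step 8**
Reactants: 13 3-methylbut-2-en-1-ol; 14 (2E)-2-methylbut-2-enoyl chloride
Product: 15 3-methylbut-2-en-1-yl (2E)-2-methylbut-2-enoate
Conditions: Et3N, DMAP (cat.), CH2Cl2, 0 °C → rt
Reagents that add atoms: none
Why: acylation of a primary allylic alcohol by an acid chloride under nucleophilic catalysis, which should keep the (E)-geometry of the tigloyl unit.

**Step 9**
Reactants: 15 3-methylbut-2-en-1-yl (2E)-2-methylbut-2-enoate
Product: 16 (2E)-3-methyl-4-oxobut-2-en-1-yl (2E)-2-methylbut-2-enoate
Conditions: SeO2 (1.3 equiv), 1,4-dioxane, 80 °C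
Reagents that add atoms: selenium dioxide, O=[Se]=O
Why: Riley allylic oxidation (ene reaction then 2,3-sigmatropic shift), which on a 2-methylprop-1-enyl group is known to oxidise the (E)-methyl group selectively and should leave the electron-poor tiglate alkene untouched, giving the (E)-enal.

**Step 10**
Reactants: 16 (2E)-3-methyl-4-oxobut-2-en-1-yl (2E)-2-methylbut-2-enoate
Product: 17 (2E)-2-methyl-4-{[(2E)-2-methylbut-2-enoyl]oxy}but-2-enoic acid
Conditions: NaClO2, NaH2PO4, 2-methylbut-2-ene, t-BuOH/H2O, 0 °C → rt
Reagents that add atoms: sodium chlorite, [Na+].[O-]Cl=O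
Why: Pinnick oxidation, the standard conversion of an enal to the enoic acid without touching alkene geometry or the ester, with the alkene scavenger removing hypochlorite.

**Step 11**
Reactants: 12 (1S,3R,4R,6S)-3-hydroxy-1-methyl-4-(prop-1-en-2-yl)-7-oxabicyclo[4.1.0]heptan-2-one; 17 (2E)-2-methyl-4-{[(2E)-2-methylbut-2-enoyl]oxy}but-2-enoic acid
Product: 18 (1S,3R,4R,6S)-1-methyl-2-oxo-4-(prop-1-en-2-yl)-7-oxabicyclo[4.1.0]heptan-3-yl (2E)-2-methyl-4-{[(2E)-2-methylbut-2-enoyl]oxy}but-2-enoate
Conditions: DCC, DMAP (cat.), CH2Cl2, 0 °C → rt
Reagents that add atoms: none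
Why: Steglich esterification of the equatorial secondary hydroxyl under near-neutral conditions, which should leave the oxirane, the ketone α-centre and both (E)-enoates unchanged and forms no new stereocentre.

**Compound list**

1 | 5-bromo-2-methylpent-2-ene | CC(C)=CCCBr | starting material
2 | triphenylphosphine | c1ccc(cc1)P(c1ccccc1)c1ccccc1 | starting material
3 | (4-methylpent-3-en-1-yl)triphenylphosphonium bromide | CC(C)=CCC[P+](c1ccccc1)(c1ccccc1)c1ccccc1.[Br-] | intermediate
4 | methyl 2,2-dimethyl-1,3-dioxolane-4-carboxylate (racemate) | COC(=O)C1COC(C)(C)O1 | starting material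
5 | N-methoxy-N,2,2-trimethyl-1,3-dioxolane-4-carboxamide | CON(C)C(=O)C1COC(C)(C)O1 | intermediate (not isolated)
6 | 1-(2,2-dimethyl-1,3-dioxolan-4-yl)ethan-1-one | CC(=O)C1COC(C)(C)O1 | intermediate
7 | (4-methylpent-3-en-1-ylidene)triphenyl-λ5-phosphane | CC(C)=CCC=P(c1ccccc1)(c1ccccc1)c1ccccc1 | intermediate (not isolated)
8 | 2,2-dimethyl-4-[(2Z)-6-methylhepta-2,5-dien-2-yl]-1,3-dioxolane | CC(C)=CC/C=C(/C)C1COC(C)(C)O1 | intermediate
9 | (3Z)-3,7-dimethylocta-3,6-diene-1,2-diol | CC(C)=CC/C=C(/C)C(O)CO | intermediate
10 | (3Z)-3,7-dimethyl-2-oxoocta-3,6-dienal | CC(C)=CC/C=C(/C)C(=O)C=O | intermediate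
11 | (5R,6R)-6-hydroxy-2-methyl-5-(prop-1-en-2-yl)cyclohex-2-en-1-one | C=C(C)[C@H]1CC=C(C)C(=O)[C@@H]1O | intermediate
12 | (1S,3R,4R,6S)-3-hydroxy-1-methyl-4-(prop-1-en-2-yl)-7-oxabicyclo[4.1.0]heptan-2-one | C=C(C)[C@H]1C[C@@H]2O[C@]2(C)C(=O)[C@@H]1O | intermediate
13 | 3-methylbut-2-en-1-ol | CC(C)=CCO | starting material
14 | (2E)-2-methylbut-2-enoyl chloride | C/C=C(\C)C(=O)Cl | starting material
15 | 3-methylbut-2-en-1-yl (2E)-2-methylbut-2-enoate | C/C=C(\C)C(=O)OCC=C(C)C | intermediate
16 | (2E)-3-methyl-4-oxobut-2-en-1-yl (2E)-2-methylbut-2-enoate | C/C=C(\C)C(=O)OC/C=C(\C)C=O | intermediate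
17 | (2E)-2-methyl-4-{[(2E)-2-methylbut-2-enoyl]oxy}but-2-enoic acid | C/C=C(\C)C(=O)OC/C=C(\C)C(=O)O | intermediate
18 | (1S,3R,4R,6S)-1-methyl-2-oxo-4-(prop-1-en-2-yl)-7-oxabicyclo[4.1.0]heptan-3-yl (2E)-2-methyl-4-{[(2E)-2-methylbut-2-enoyl]oxy}but-2-enoate | C=C(C)[C@H]1C[C@@H]2O[C@]2(C)C(=O)[C@@H]1OC(=O)/C(C)=C/COC(=O)/C(C)=C/C | target

**Step count**

Total steps: 11. Longest linear sequence: 7 steps (steps 2, 3, 4, 5, 6, 7 and 11; the branch through step 1 is equally long).

**Steps most likely to fail**

1. Step 6. The ligand may give poor face selectivity at the chelated aldehyde, the uncatalysed racemic cyclisation may compete, or the chelating ketol product may inhibit the catalyst. The fallback uses known chemistry and sets out from 10. Sc(OTf)3 (5 mol %) in CH2Cl2 at low temperature should effect the same ene ring closure without asymmetric induction, giving 11 together with its mirror image (5S,6S)-6-hydroxy-2-methyl-5-(prop-1-en-2-yl)cyclohex-2-en-1-one F1. Lipase-catalysed transesterification (Burkholderia cepacia lipase, vinyl acetate, MTBE, 30 °C) is then expected, by the usual size rule for secondary alcohols with the isopropenyl-bearing ring carbon as the large group, to acetylate F1 selectively to (1S,6S)-3-methyl-2-oxo-6-(prop-1-en-2-yl)cyclohex-3-en-1-yl acetate F2. F2 is removed by chromatography and the route is rejoined at 11.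

2. Step 5. The amine base may deprotonate the doubly allylic CH2 (giving double-bond migration into conjugation or Z-to-E isomerisation), and the very electrophilic 2-oxo-aldehyde may hydrate or oligomerise on work-up. The fallback sets out from 9 and avoids amine base by oxidising the two carbinols one at a time. Selective silylation of the primary hydroxyl (TBSCl, imidazole, CH2Cl2, 0 °C) gives (3Z)-1-[(tert-butyldimethylsilyl)oxy]-3,7-dimethylocta-3,6-dien-2-ol F3. Dess–Martin oxidation (NaHCO3 buffer) gives (3Z)-1-[(tert-butyldimethylsilyl)oxy]-3,7-dimethylocta-3,6-dien-2-one F4. HF·pyridine in THF releases (3Z)-1-hydroxy-3,7-dimethylocta-3,6-dien-2-one F5, and a second Dess–Martin oxidation of this ketol returns to the route at 10.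

3. Step 7. Hydroxide may isomerise the free α-ketol through its enediol (epimerisation or 1,2-carbonyl transposition), and hydroperoxide may cleave the ketol oxidatively in competition with conjugate addition. The fallback sets out from 11 and masks the hydroxyl. TESCl and imidazole in CH2Cl2 give (5R,6R)-2-methyl-5-(prop-1-en-2-yl)-6-[(triethylsilyl)oxy]cyclohex-2-en-1-one F6. Nucleophilic epoxidation (t-BuOOH, DBU, CH2Cl2, or H2O2/NaOH as in step 7) should again occur anti to isopropenyl and give (1S,3R,4R,6S)-1-methyl-4-(prop-1-en-2-yl)-3-[(triethylsilyl)oxy]-7-oxabicyclo[4.1.0]heptan-2-one F7. HF·pyridine in THF at 0 °C then removes the silyl group and returns to the route at 12.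

**Further compounds**

F1 | step 6 | (5S,6S)-6-hydroxy-2-methyl-5-(prop-1-en-2-yl)cyclohex-2-en-1-one | C=C(C)[C@@H]1CC=C(C)C(=O)[C@H]1O
F2 | step 6 | (1S,6S)-3-methyl-2-oxo-6-(prop-1-en-2-yl)cyclohex-3-en-1-yl acetate | C=C(C)[C@@H]1CC=C(C)C(=O)[C@H]1OC(C)=O
F3 | step 5 | (3Z)-1-[(tert-butyldimethylsilyl)oxy]-3,7-dimethylocta-3,6-dien-2-ol | CC(C)=CC/C=C(/C)C(O)CO[Si](C)(C)C(C)(C)C
F4 | step 5 | (3Z)-1-[(tert-butyldimethylsilyl)oxy]-3,7-dimethylocta-3,6-dien-2-one | CC(C)=CC/C=C(/C)C(=O)CO[Si](C)(C)C(C)(C)C
F5 | step 5 | (3Z)-1-hydroxy-3,7-dimethylocta-3,6-dien-2-one | CC(C)=CC/C=C(/C)C(=O)CO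
F6 | step 7 | (5R,6R)-2-methyl-5-(prop-1-en-2-yl)-6-[(triethylsilyl)oxy]cyclohex-2-en-1-one | C=C(C)[C@H]1CC=C(C)C(=O)[C@@H]1O[Si](CC)(CC)CC
F7 | step 7 | (1S,3R,4R,6S)-1-methyl-4-(prop-1-en-2-yl)-3-[(triethylsilyl)oxy]-7-oxabicyclo[4.1.0]heptan-2-one | C=C(C)[C@H]1C[C@@H]2O[C@]2(C)C(=O)[C@@H]1O[Si](CC)(CC)CC
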